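Remark on the chemistry: atom labels C1–C15 follow the germacrane skeleton (C1–C10 ring, C11/C12/C13 lactone carbons, C14 on C10, C15 on C4). The C7 oxygen is carried as a triethylsilyl enol ether, and 11, 13 and (Z)-2-methylbut-2-enoic acid are assumed to be purchased.

## Analysis of the target

Target 26 is a germacranolide: a ten-membered carbocycle (C1–C10) with a (Z)-olefin at C1=C10 and an (E)-olefin at C4=C5, and an α-methylene-γ-butyrolactone (O–C6, C7, C11=C13, C12=O) fused across C6–C7. Four contiguous stereocentres run from C6 to C9 (6S,7R,8S,9R). The lactone is cis-fused, so H6 and the tertiary hydroxyl on C7 share one face of the five-membered ring; the C8 angelate and the C9 hydroxyl are syn along the C7–C10 chain; C7 is fully substituted. The sensitive groups are the exocyclic enoate (a Michael acceptor), the angelate (it isomerises to the tiglate and migrates to neighbouring hydroxyls), the allylic C9 alcohol with the 1,5-diene (acid triggers transannular cyclisation), and the allylic C6–O bond of the lactone. The hard parts are the medium ring with two trisubstituted olefins of opposite geometry and the O6/O7/O8/O9 array around a quaternary carbinol; a carbanion at C7 is ruled out because it would expel the oxygen on C8. The plan rests on the C6–C7 bond: C6 is a lactone CH–O and C7 carries the acrylate unit C11(=C13)–C12, which is the pattern left when the γ-carbon of a 2-alkoxycarbonyl allylboronate adds to an aldehyde and the new alkoxide closes onto the ester. Cutting there also divides 26 into a C1–C6 dienyl half without stereocentres and a C7–C9 half whose only stereocentre (C8) can be bought. The second bond to cut, C9–C10, joins an aldehyde-derived carbinol to the iodine-bearing carbon of a (Z)-alkenyl iodide.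

## Retrosynthetic reasoning

C9–C10 (26 ⇒ 24). The ring is opened between the allylic carbinol C9 and the olefinic carbon C10. This cut gives two groups that tolerate the rest of the molecule, an aldehyde and a (Z)-alkenyl iodide, and it lets both olefin geometries be fixed beforehand in open-chain chemistry. Cutting C5–C6 or C2–C3 would break up the dienyl half and offers no comparably mild closure. Forward, a chromium/nickel-mediated intramolecular addition of the alkenyl iodide to the aldehyde has to close the ring with retention of the C1=C10 geometry and set C9.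

Adjusting the triol (24 ⇒ 23 ⇒ 22 ⇒ 21 ⇒ 20 ⇒ 19). The aldehyde comes from the primary alcohol at C9. Before that, the secondary C8 hydroxyl must receive the (Z)-2-methylbut-2-enoyl group while O9 is blocked. The order follows the steric ranking primary > secondary > tertiary in triol 20, which is released from 19 by one acid treatment. The ester goes on at the open-chain stage, where the C8 and C9 hydroxyls still differ in kind; after ring closure two secondary hydroxyls would have to be told apart.

C6–C7 and O6–C12 (19 ⇒ 10 + 17). Both lactone bonds that are absent from the two halves are cut at once. Cutting C7–C11 would need a hindered C7 ketone as acceptor, and cutting C7–C8 would need a C7 carbanion β to oxygen. Cutting C6–C7 needs neither, gives fragments of similar size (10 and 17), and aldehyde 10 has no α-stereocentre to lose. Forward, the reaction must form C6–C7 through the γ-carbon of the allylboronate, turn the enol ether geometry of 17 into the cis relation of the two arms, select one face of C7 under the influence of C8, and lactonise.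

Fragment 2 (17 ⇒ 15 ⇒ 12 ⇒ 11 + 13). 17 is the enol ether of a β-keto ester, so the O7–Si bond is cut first, then C11–C13 (to 12 and 13), then C7–C11 by a Claisen disconnection back to 11. The order matters. A preformed enol ether cannot be metalated at C11, because base would take the more acidic C8 hydrogen and expel the dioxolane oxygen; the doubly activated C11–H of 12 is alkylated under mild conditions instead. The oxygen is capped with silicon and not with a benzyl-type group, because a hard silicon electrophile attacks the enolate oxygen inside the metal chelate that fixes the geometry, whereas benzylic halides would alkylate carbon. The silyl ether is shed together with the acetonide right after the fragment union.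

Fragment 1 (10 ⇒ 9 ⇒ 8 ⇒ 3 + 4 ⇒ 2 ⇒ 1). The enal is traced to allylic acetate 8. The (Z)-iodoalkene is cut at C1=C10 into aldehyde 3 and a two-carbon phosphorus ylide from 4, the usual disconnection of a (Z)-2-iodo-2-alkene. 3 comes from cleavage of the remote trisubstituted olefin of 1, whose (E)-olefin becomes C4=C5 of the target.

## Alternatives that were turned down

Alternative 1: The ring is cut at C1–C2, an sp2–sp3 bond remote from every stereocentre. Forward, 9-BBN-H would hydroborate the terminal vinyl group of the open-chain iodo-diene A2, and PdCl2(dppf) with aqueous Cs2CO3 would couple the C2 borane with the (Z)-alkenyl iodide at C1 to give the ten-membered diene A1. In its favour: no stereocentre is made at ring closure, the olefin geometry is carried over with retention, and C6–C9 are set in the open chain. On this point it is stronger than the chosen route, whose ring closure must also set C9. Against it for this target: A1 still lacks the lactone. The silylethynyl carbinol at C7 would have to be converted into the α-methylene lactone, three protecting groups exchanged and the angelate introduced, all on a strained, acid-sensitive medium ring. A2 must be built in one linear chain with four oxygenated centres including a tertiary propargylic one. The hydroboration must distinguish the vinyl end of a conjugated diene from a silyl alkyne. A ten-membered ring is the least favourable size for a B-alkyl coupling, where β-hydride elimination and oligomerisation compete. The chosen strategy offers convergence instead: lactone, quaternary carbinol and C6 arise in the fragment union, and the ring closure delivers the target itself.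

Alternative 2: The lactone is cut at C7–C11 on a preformed ring. Forward, quinuclidine would add to the O6 acrylate of the ten-membered ketone A4, and the resulting enolate would attack the C7 ketone to give A3, the target with O8 and O9 still protected. In its favour: the tether can only deliver the acrylate to the face of C7 syn to O6, so the cis fusion is guaranteed. This is stronger than the chosen route, where the same relation depends on an enol ether geometry and a chair transition state. Methylene and tertiary hydroxyl also arise in one atom-economic step. Against it: ketones are poor acceptors in this reaction, and this one is flanked by two oxygen-bearing stereocentres (C6, C8), both α to the carbonyl and open to epimerisation or β-elimination by the amine. A4 itself is a ten-membered α,α'-dioxygenated dienone that has to be made first, so the ring problem is only moved and transannular reactions become a concern. The chosen route sets C7 in an open-chain, base-free, closed transition state and forms the ring last.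

Alternative 3: The ring arises by forming C2–C3 while breaking C5–C10. Forward, KH and 18-crown-6 would convert the cyclohexanol A6 into its alkoxide, a [3,3] shift would open the ten-membered ring, and PhNTf2 would trap the C1=C10 enolate as enol triflate A5. In its favour: the ring forms without high dilution, both olefin geometries follow from the cis arrangement on the six-membered ring, and C6–C9 can be set with cyclohexane conformational control. On ring formation it is stronger than a macrocyclisation. Against it: A6 needs six contiguous stereocentres, two of them fully substituted, and two (C5, C10) are destroyed in the key step. The strongly basic medium meets β-alkoxy groups next to the alkoxide and the enolate. Afterwards C14 must be introduced at the triflate, the lactone built from the 2-propenyl side chain by oxidation-state changes, three protecting groups removed and the angelate installed. The chosen route takes the (E)-olefin from 1 and the (Z)-olefin from one olefination, and needs no oxidation-state change on the lactone carbons.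

Key step: step 9

## Steps

Step 1
Reactants: 1 geranyl acetate
Product: 2 (2E)-5-(3,3-dimethyloxiran-2-yl)-3-methylpent-2-en-1-yl acetate (racemic at the epoxide carbon)
Conditions: mCPBA (1.05 equiv), CH2Cl2, 0 °C
Reagents that add atoms: mCPBA, OOC(=O)c1cccc(Cl)c1
Why: Prilezhaev epoxidation; the remote trisubstituted olefin is more electron-rich than the one bearing the allylic acetate, so one equivalent of peracid should react there, and the new stereocentre is cleaved in step 2.

Step 2
Reactants: 2 epoxide
Product: 3 (2E)-3-methyl-6-oxohex-2-en-1-yl acetate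
Conditions: H5IO6 (1.2 equiv), THF/H2O, 0 °C → rt
Reagents that add atoms: none
Why: Acid-promoted epoxide hydration and periodate (Malaprade) glycol cleavage in one pot; the remaining olefin and the acetate are inert.

Step 3
Reactants: 3 aldehyde; 4 ethyltriphenylphosphonium bromide
Product: 8 (2E,6Z)-7-iodo-3-methylocta-2,6-dien-1-yl acetate, via ethylidenetriphenylphosphorane 5 (not isolated), via (1-iodoethyl)triphenylphosphonium iodide 6 (not isolated), via (1-iodoethylidene)triphenylphosphorane 7 (not isolated)
Conditions: 4 (1.4 equiv), n-BuLi, THF, 0 °C; I2, −78 °C; NaN(SiMe3)2, −78 → −20 °C; then 3, −78 °C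
Reagents that add atoms: iodine, II
Why: Wittig olefination with an α-iodo ylide (Stork–Zhao-type iodoalkylidenation); the non-stabilised ylide adds under kinetic control through the cis-oxaphosphetane, which places iodine cis to the chain and should give mainly the (Z)-2-iodo-2-alkene, and the acetate survives at −78 °C.

Step 4
Reactants: 8 allylic acetate
Product: 9 (2E,6Z)-7-iodo-3-methylocta-2,6-dien-1-ol
Conditions: K2CO3 (0.2 equiv), MeOH, 0 °C → rt
Reagents that add atoms: none
Why: Base-catalysed transesterification to methanol; alkenyl iodide and olefins are untouched.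

Step 5
Reactants: 9 allylic alcohol
Product: 10 (2E,6Z)-7-iodo-3-methylocta-2,6-dienal (fragment 1)
Conditions: MnO2 (20 equiv), CH2Cl2, rt
Reagents that add atoms: none
Why: Allylic alcohol oxidation with MnO2 stops at the aldehyde under neutral conditions, so the (E)-enal geometry and the alkenyl iodide should be kept.

Step 6
Reactants: 11 methyl (4S)-2,2-dimethyl-1,3-dioxolane-4-carboxylate
Product: 12 methyl 3-[(4S)-2,2-dimethyl-1,3-dioxolan-4-yl]-3-oxopropanoate
Conditions: LiN(i-Pr)2 (2.2 equiv), methyl acetate (2.2 equiv), THF, −78 °C; then 11, −78 → −40 °C; AcOH, −78 °C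
Reagents that add atoms: methyl acetate, COC(C)=O
Why: Crossed Claisen condensation; the α-alkoxy ester is a good acyl acceptor, and the product sits in the flask as its C11 enolate, so the C8 hydrogen is not removed and the stereocentre from 11 is kept.

Step 7
Reactants: 12 β-keto ester; 13 2-(iodomethyl)-4,4,5,5-tetramethyl-1,3,2-dioxaborolane
Product: 15 methyl 3-[(4S)-2,2-dimethyl-1,3-dioxolan-4-yl]-3-oxo-2-[(4,4,5,5-tetramethyl-1,3,2-dioxaborolan-2-yl)methyl]propanoate (both C11 epimers), via sodium enolate of the keto ester 14 (not isolated)
Conditions: NaH (1.0 equiv), THF, 0 °C; then 13 (1.05 equiv), 0 °C → rt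
Reagents that add atoms: none
Why: C-alkylation of a stabilised sodium enolate by an α-boryl alkyl iodide (SN2 at a carbon activated by the neighbouring boron), the known entry to β-boryl carbonyl compounds; the new C11 centre is a mixture that is erased in step 8.

Step 8
Reactants: 15 borylmethyl β-keto ester
Product: 17 methyl (2Z)-3-[(4S)-2,2-dimethyl-1,3-dioxolan-4-yl]-2-[(4,4,5,5-tetramethyl-1,3,2-dioxaborolan-2-yl)methyl]-3-[(triethylsilyl)oxy]prop-2-enoate (fragment 2), via sodium chelate enolate 16 (not isolated)
Conditions: NaH (1.1 equiv), THF, 0 °C; then Et3SiCl (1.2 equiv), 0 °C; non-aqueous work-up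
Reagents that add atoms: chlorotriethylsilane, CC[Si](Cl)(CC)CC
Why: O-silylation of a β-keto ester enolate with a hard silicon electrophile; the six-membered sodium chelate between the two carbonyl oxygens holds O7 cis to the ester, so the (Z)-enol ether with C8 cis to CH2B should result, and C8 is untouched because only C11–H is acidic enough for NaH.

Step 9
Reactants: 10 fragment 1; 17 fragment 2
Product: 19 (4R,5S)-4-[(4S)-2,2-dimethyl-1,3-dioxolan-4-yl]-5-[(1E,5Z)-6-iodo-2-methylhepta-1,5-dien-1-yl]-3-methylidene-4-[(triethylsilyl)oxy]oxolan-2-one, via open-chain pinacol borate 18 (not isolated)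
Conditions: 10 (1.0 equiv), 17 (1.3 equiv), Sc(OTf)3 (10 mol%), 2,6-di-tert-butylpyridine (20 mol%), 4 Å MS, toluene, −20 °C → rt (40 °C if lactone closure lags)
Reagents that add atoms: none
Why: Sc(OTf)3 binds a pinacolate oxygen of 17 and raises the electrophilicity of boron, the aldehyde oxygen of 10 coordinates to boron, and the allyl unit is transferred through a six-membered chair in which C7 bonds to C6 and the double bond moves to C11=C13, giving borate 18. The closest known reaction type is the Lewis-acid-catalysed allylboration of aldehydes with 3,3-disubstituted 2-alkoxycarbonyl allylboronates, which gives α-methylene-γ-lactones with a fully substituted β-carbon; that precedent covers carbon substituents at the γ-carbon, while γ-alkoxyallylboronates without the ester are known to add through their oxygen-bearing carbon. The lactone then closes when the borate oxygen O6 attacks the C12 ester (5-exo-trig acyl substitution), with methoxide passing to boron. C6 is controlled by the chair with the dienyl arm of 10 equatorial together with the (Z)-geometry of 17 (C8 axial, silyloxy group equatorial), which places the C5 arm and the C8 arm cis on the lactone. C7 is controlled by C8: A(1,3) strain with the CH2B group holds the C8–H bond in the olefin plane, and the aldehyde should add to the face anti to the C8–O bond, which gives 7R and, through the chair, 6S. The step needs attack through C7 and not through the enol ether carbon C11, which the boron-centred cyclic transition state enforces; 1,2-addition to the enal is inherent to allylboration. It also needs the enol ether geometry to survive, for which the hindered pyridine, the sieves and the low temperature keep protic acid away. The alkenyl iodide, the acetonide and the remote olefin are not expected to react with catalytic Sc(OTf)3 in dry toluene.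

Step 10
Reactants: 19 silyl ether acetonide
Product: 20 (4S,5S)-4-[(1S)-1,2-dihydroxyethyl]-4-hydroxy-5-[(1E,5Z)-6-iodo-2-methylhepta-1,5-dien-1-yl]-3-methylideneoxolan-2-one
Conditions: 1 M HCl, THF, 0 °C → rt
Reagents that add atoms: none
Why: Acid hydrolysis removes the dioxolane and the tertiary triethylsilyl ether in one operation; the lactone, the alkenyl iodide and the olefin should tolerate dilute acid at room temperature (the C7 descriptor changes only because the CIP ranking changes).

Step 11
Reactants: 20 triol
Product: 21 (4S,5S)-4-hydroxy-4-[(1S)-1-hydroxy-2-[(triethylsilyl)oxy]ethyl]-5-[(1E,5Z)-6-iodo-2-methylhepta-1,5-dien-1-yl]-3-methylideneoxolan-2-one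
Conditions: Et3SiCl (1.05 equiv), Et3N, DMAP (5 mol%), CH2Cl2, −40 °C
Reagents that add atoms: chlorotriethylsilane, CC[Si](Cl)(CC)CC
Why: Silylation under steric control; the primary C9 hydroxyl should react far faster than the neopentyl-like secondary C8 hydroxyl and the tertiary C7 hydroxyl.

Step 12
Reactants: 21 diol
Product: 22 (1S)-1-[(2S,3R)-3-hydroxy-2-[(1E,5Z)-6-iodo-2-methylhepta-1,5-dien-1-yl]-4-methylidene-5-oxooxolan-3-yl]-2-[(triethylsilyl)oxy]ethyl (2Z)-2-methylbut-2-enoate
Conditions: (Z)-2-methylbut-2-enoic acid (3 equiv), 2,4,6-trichlorobenzoyl chloride (3 equiv), Et3N, toluene, rt; then 21, 75 °C, no DMAP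
Reagents that add atoms: (Z)-2-methylbut-2-enoic acid (angelic acid), OC(=O)/C(C)=C\C
Why: Yamaguchi-type acylation by the preformed mixed anhydride without a nucleophilic catalyst, conditions under which the (Z)-acyl group is transferred without isomerisation to the tiglate; the tertiary C7 hydroxyl is too hindered to compete.

Step 13
Reactants: 22 silyl ether
Product: 23 (1S)-2-hydroxy-1-[(2S,3R)-3-hydroxy-2-[(1E,5Z)-6-iodo-2-methylhepta-1,5-dien-1-yl]-4-methylidene-5-oxooxolan-3-yl]ethyl (2Z)-2-methylbut-2-enoate
Conditions: HF·pyridine, pyridine, THF, 0 °C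
Reagents that add atoms: none
Why: Fluoride cleavage of the primary silyl ether in a buffered, slightly acidic medium, chosen because base-catalysed migration of the angelate is then slow.

Step 14
Reactants: 23 primary alcohol
Product: 24 (1R)-1-[(2S,3R)-3-hydroxy-2-[(1E,5Z)-6-iodo-2-methylhepta-1,5-dien-1-yl]-4-methylidene-5-oxooxolan-3-yl]-2-oxoethyl (2Z)-2-methylbut-2-enoate
Conditions: Dess–Martin periodinane, CH2Cl2, 0 °C → rt; crude aldehyde used at once
Reagents that add atoms: none
Why: Dess–Martin oxidation takes the primary alcohol to the aldehyde without base, so C8 should not epimerise and the tertiary alcohol is inert (the C8 descriptor changes only by CIP ranking).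

Step 15
Reactants: 24 iodo aldehyde
Product: 26 CNP0292337.1, (3aR,4S,5R,6Z,10E,11aS)-3a,5-dihydroxy-6,10-dimethyl-3-methylidene-2-oxo-2,3,3a,4,5,8,9,11a-octahydrocyclodeca[b]furan-4-yl (2Z)-2-methylbut-2-enoate, via alkenylchromium dichloride 25 (not isolated)
Conditions: CrCl2 (12 equiv), NiCl2 (0.2 equiv), degassed DMSO/THF, 2 mM by syringe pump, rt
Reagents that add atoms: none
Why: Nozaki–Hiyama–Kishi reaction; nickel activates the alkenyl iodide, transmetalation gives the alkenyl trivalent chromium species 25 with retention of the (Z)-geometry, and it adds only to the aldehyde, closing the ten-membered ring next to the cis-disposed lactone arms. C9 is set under substrate control: the aldehyde C–H should eclipse the C1=C10 plane to avoid A(1,3) strain with C2, and the oxygen–chromium unit should stay on the outer rim of the forming ring, an arrangement that is expected to expose the Re face (9R), although this is not secured by a rule.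

## Compound list

1 | geranyl acetate, (2E)-3,7-dimethylocta-2,6-dien-1-yl acetate | CC(C)=CCC/C(C)=C/COC(C)=O | starting material
2 | (2E)-5-(3,3-dimethyloxiran-2-yl)-3-methylpent-2-en-1-yl acetate | CC(=O)OC/C=C(\C)CCC1OC1(C)C | intermediate
3 | (2E)-3-methyl-6-oxohex-2-en-1-yl acetate | CC(=O)OC/C=C(\C)CCC=O | intermediate
4 | ethyltriphenylphosphonium bromide | CC[P+](c1ccccc1)(c1ccccc1)c1ccccc1.[Br-] | starting material
5 | ethylidenetriphenylphosphorane | CC=P(c1ccccc1)(c1ccccc1)c1ccccc1 | intermediate
6 | (1-iodoethyl)triphenylphosphonium iodide | CC(I)[P+](c1ccccc1)(c1ccccc1)c1ccccc1.[I-] | intermediate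
7 | (1-iodoethylidene)triphenylphosphorane | CC(I)=P(c1ccccc1)(c1ccccc1)c1ccccc1 | intermediate
8 | (2E,6Z)-7-iodo-3-methylocta-2,6-dien-1-yl acetate | CC(=O)OC/C=C(\C)CC/C=C(/C)I | intermediate
9 | (2E,6Z)-7-iodo-3-methylocta-2,6-dien-1-ol | OC/C=C(\C)CC/C=C(/C)I | intermediate
10 | (2E,6Z)-7-iodo-3-methylocta-2,6-dienal (fragment 1) | O=C/C=C(\C)CC/C=C(/C)I | intermediate
11 | methyl (4S)-2,2-dimethyl-1,3-dioxolane-4-carboxylate | COC(=O)[C@@H]1COC(C)(C)O1 | starting material
12 | methyl 3-[(4S)-2,2-dimethyl-1,3-dioxolan-4-yl]-3-oxopropanoate | COC(=O)CC(=O)[C@@H]1COC(C)(C)O1 | intermediate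
13 | 2-(iodomethyl)-4,4,5,5-tetramethyl-1,3,2-dioxaborolane | ICB1OC(C)(C)C(C)(C)O1 | starting material
14 | sodium (1Z)-1-[(4S)-2,2-dimethyl-1,3-dioxolan-4-yl]-3-methoxy-3-oxoprop-1-en-1-olate | COC(=O)/C=C(\[O-])[C@@H]1COC(C)(C)O1.[Na+] | intermediate
15 | methyl 3-[(4S)-2,2-dimethyl-1,3-dioxolan-4-yl]-3-oxo-2-[(4,4,5,5-tetramethyl-1,3,2-dioxaborolan-2-yl)methyl]propanoate (C11 epimers) | COC(=O)C(CB1OC(C)(C)C(C)(C)O1)C(=O)[C@@H]2COC(C)(C)O2 | intermediate
16 | sodium (1Z)-enolate of 15 | COC(=O)/C(CB1OC(C)(C)C(C)(C)O1)=C(\[O-])[C@@H]2COC(C)(C)O2.[Na+] | intermediate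
17 | methyl (2Z)-3-[(4S)-2,2-dimethyl-1,3-dioxolan-4-yl]-2-[(4,4,5,5-tetramethyl-1,3,2-dioxaborolan-2-yl)methyl]-3-[(triethylsilyl)oxy]prop-2-enoate (fragment 2) | COC(=O)/C(CB1OC(C)(C)C(C)(C)O1)=C(\O[Si](CC)(CC)CC)[C@@H]2COC(C)(C)O2 | intermediate
18 | open-chain pinacol borate: methyl 2-methylidene-3-(triethylsilyloxy)-3-[(4S)-dioxolanyl]-4-(pinacolboryloxy)alkenoate with 6S,7R centres | COC(=O)C(=C)[C@](O[Si](CC)(CC)CC)([C@@H]1COC(C)(C)O1)[C@@H](OB2OC(C)(C)C(C)(C)O2)/C=C(\C)CC/C=C(/C)I | intermediate
19 | (4R,5S)-4-[(4S)-2,2-dimethyl-1,3-dioxolan-4-yl]-5-[(1E,5Z)-6-iodo-2-methylhepta-1,5-dien-1-yl]-3-methylidene-4-[(triethylsilyl)oxy]oxolan-2-one | C=C1C(=O)O[C@@H](/C=C(\C)CC/C=C(/C)I)[C@@]1(O[Si](CC)(CC)CC)[C@@H]2COC(C)(C)O2 | intermediate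
20 | (4S,5S)-4-[(1S)-1,2-dihydroxyethyl]-4-hydroxy-5-[(1E,5Z)-6-iodo-2-methylhepta-1,5-dien-1-yl]-3-methylideneoxolan-2-one | C=C1C(=O)O[C@@H](/C=C(\C)CC/C=C(/C)I)[C@@]1(O)[C@@H](O)CO | intermediate
21 | (4S,5S)-4-hydroxy-4-[(1S)-1-hydroxy-2-[(triethylsilyl)oxy]ethyl]-5-[(1E,5Z)-6-iodo-2-methylhepta-1,5-dien-1-yl]-3-methylideneoxolan-2-one | C=C1C(=O)O[C@@H](/C=C(\C)CC/C=C(/C)I)[C@@]1(O)[C@@H](O)CO[Si](CC)(CC)CC | intermediate
22 | (1S)-1-[(2S,3R)-3-hydroxy-2-[(1E,5Z)-6-iodo-2-methylhepta-1,5-dien-1-yl]-4-methylidene-5-oxooxolan-3-yl]-2-[(triethylsilyl)oxy]ethyl (2Z)-2-methylbut-2-enoate | C=C1C(=O)O[C@@H](/C=C(\C)CC/C=C(/C)I)[C@@]1(O)[C@@H](OC(=O)/C(C)=C\C)CO[Si](CC)(CC)CC | intermediate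
23 | (1S)-2-hydroxy-1-[(2S,3R)-3-hydroxy-2-[(1E,5Z)-6-iodo-2-methylhepta-1,5-dien-1-yl]-4-methylidene-5-oxooxolan-3-yl]ethyl (2Z)-2-methylbut-2-enoate | C=C1C(=O)O[C@@H](/C=C(\C)CC/C=C(/C)I)[C@@]1(O)[C@@H](OC(=O)/C(C)=C\C)CO | intermediate
24 | (1R)-1-[(2S,3R)-3-hydroxy-2-[(1E,5Z)-6-iodo-2-methylhepta-1,5-dien-1-yl]-4-methylidene-5-oxooxolan-3-yl]-2-oxoethyl (2Z)-2-methylbut-2-enoate | C=C1C(=O)O[C@@H](/C=C(\C)CC/C=C(/C)I)[C@@]1(O)[C@@H](OC(=O)/C(C)=C\C)C=O | intermediate
25 | alkenylchromium dichloride of 24 (CrCl2 on C10 in place of iodine) | C=C1C(=O)O[C@@H](/C=C(\C)CC/C=C(/C)[Cr](Cl)Cl)[C@@]1(O)[C@@H](OC(=O)/C(C)=C\C)C=O | intermediate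
26 | CNP0292337.1, (3aR,4S,5R,6Z,10E,11aS)-3a,5-dihydroxy-6,10-dimethyl-3-methylidene-2-oxo-2,3,3a,4,5,8,9,11a-octahydrocyclodeca[b]furan-4-yl (2Z)-2-methylbut-2-enoate | C=C1C(=O)O[C@H]2/C=C(\C)CC/C=C(/C)[C@@H](O)[C@H](OC(=O)/C(C)=C\C)[C@@]12O | target

## Step count and weak points

Total: 15 steps. Longest linear sequence: 12 steps (steps 1–5 and 9–15); fragment 2 takes 3 steps (6–8).

Step 9 (key step). The most likely failure is a slow allyl transfer: the enol ether oxygen and the ester make C7=C11 a push–pull olefin, which lowers the electron density at C7, the carbon that has to attack. While the addition waits, acid-induced rotation about C7=C11, loss of the silyl group or attack of C11 on the aldehyde can take over. Isomerisation of the enal and a weak preference for the face anti to the C8–O bond would add further diastereomers. Fallback, setting out from 17 and 10 and returning at 19: the boronate is replaced by a more nucleophilic allylmetal that keeps the closed transition state. Oxidation of the C–B bond of 17 with anhydrous Me3NO in THF would give methyl (2Z)-3-[(4S)-2,2-dimethyl-1,3-dioxolan-4-yl]-2-(hydroxymethyl)-3-[(triethylsilyl)oxy]prop-2-enoate F1, and CBr4/PPh3 would convert it into methyl (2E)-2-(bromomethyl)-3-[(4S)-2,2-dimethyl-1,3-dioxolan-4-yl]-3-[(triethylsilyl)oxy]prop-2-enoate F2 (same spatial arrangement, descriptor changed by ranking). CrCl2 in THF with 10 (Nozaki–Hiyama allylation) would then form a γ,γ-disubstituted allylchromium species, which keeps its geometry, adds through the same chair and lactonises to 19.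

Step 15. Poor facial selectivity at C9 is the main risk, because the open-chain Felkin-type bias of an α-acyloxy aldehyde points to the 8,9-anti epimer while the target is 8,9-syn; intermolecular coupling competes if the dilution is insufficient. Fallback, setting out from 24 and returning at 26: if the cyclisation gives mainly the C9 epimer of 26 F3, it would be oxidised with Dess–Martin periodinane to the C9 ketone (the C1=C10 enone) F4 and reduced with NaBH4/CeCl3 at −78 °C, where hydride delivery from the ring periphery, or a reagent-controlled reduction if needed, should give the 9R alcohol 26.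

Step 8. Loss of chelate control is the risk: if the enolate oxygen binds the neighbouring boron or the sodium chelate opens, silylation gives the (E)-enol ether, which would lead to the trans-fused lactone in step 9. Fallback, setting out from 11 and returning at 20: the geometry is locked in a ring. Claisen condensation of 11 with the lithium enolate of tert-butyl acetate would give tert-butyl 3-[(4S)-2,2-dimethyl-1,3-dioxolan-4-yl]-3-oxopropanoate F5, and alkylation with 13 would give its 2-(pinacolborylmethyl) derivative F6. Acetone, trifluoroacetic anhydride and trifluoroacetic acid would then close 6-[(4S)-2,2-dimethyl-1,3-dioxolan-4-yl]-2,2-dimethyl-5-[(4,4,5,5-tetramethyl-1,3,2-dioxaborolan-2-yl)methyl]-4H-1,3-dioxin-4-one F7, in which O7 is necessarily cis to the carbonyl. The same Sc(OTf)3-catalysed union with 10 would expel acetone on lactonisation and give (4R,5S)-4-[(4S)-2,2-dimethyl-1,3-dioxolan-4-yl]-4-hydroxy-5-[(1E,5Z)-6-iodo-2-methylhepta-1,5-dien-1-yl]-3-methylideneoxolan-2-one F8, and dilute HCl would hydrolyse the acetonide to 20.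

Step 13. Migration of the angelate from O8 to the freed primary O9, or more slowly to O7, is the risk, because the primary ester is the more stable one. Fallback, setting out from 22 and returning at 24: Swern oxidation (oxalyl chloride, DMSO, −78 °C, then Et3N) converts primary triethylsilyl ethers directly into aldehydes, so the free alcohol 23 is never formed.

Step 7. Reaction at oxygen instead of carbon is the risk: the enolate can add to boron and shift from boron to carbon, giving an enol ether O–CH2–B, and double alkylation is possible. Fallback, setting out from 11 and returning at 15: the bond order is reversed, and the lithium enolate of methyl 3-(4,4,5,5-tetramethyl-1,3,2-dioxaborolan-2-yl)propanoate is acylated with 11 in a crossed Claisen condensation, which gives 15 directly.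

## Further compounds

F1 | step 9 | methyl (2Z)-3-[(4S)-2,2-dimethyl-1,3-dioxolan-4-yl]-2-(hydroxymethyl)-3-[(triethylsilyl)oxy]prop-2-enoate | COC(=O)/C(CO)=C(\O[Si](CC)(CC)CC)[C@@H]1COC(C)(C)O1
F2 | step 9 | methyl (2E)-2-(bromomethyl)-3-[(4S)-2,2-dimethyl-1,3-dioxolan-4-yl]-3-[(triethylsilyl)oxy]prop-2-enoate | COC(=O)/C(CBr)=C(\O[Si](CC)(CC)CC)[C@@H]1COC(C)(C)O1
F3 | step 15 | C9 epimer of 26, (3aR,4S,5S,6Z,10E,11aS)-3a,5-dihydroxy-6,10-dimethyl-3-methylidene-2-oxo-2,3,3a,4,5,8,9,11a-octahydrocyclodeca[b]furan-4-yl (2Z)-2-methylbut-2-enoate | C=C1C(=O)O[C@H]2/C=C(\C)CC/C=C(/C)[C@H](O)[C@H](OC(=O)/C(C)=C\C)[C@@]12O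
F4 | step 15 | C9 ketone of 26 (C1=C10 enone, other centres as in 26) | C=C1C(=O)O[C@H]2/C=C(\C)CC/C=C(/C)C(=O)[C@H](OC(=O)/C(C)=C\C)[C@@]12O
F5 | step 8 | tert-butyl 3-[(4S)-2,2-dimethyl-1,3-dioxolan-4-yl]-3-oxopropanoate | CC(C)(C)OC(=O)CC(=O)[C@@H]1COC(C)(C)O1
F6 | step 8 | tert-butyl 3-[(4S)-2,2-dimethyl-1,3-dioxolan-4-yl]-3-oxo-2-[(4,4,5,5-tetramethyl-1,3,2-dioxaborolan-2-yl)methyl]propanoate | CC(C)(C)OC(=O)C(CB1OC(C)(C)C(C)(C)O1)C(=O)[C@@H]2COC(C)(C)O2
F7 | step 8 | 6-[(4S)-2,2-dimethyl-1,3-dioxolan-4-yl]-2,2-dimethyl-5-[(4,4,5,5-tetramethyl-1,3,2-dioxaborolan-2-yl)methyl]-4H-1,3-dioxin-4-one | CC1(C)OC(=O)C(CB2OC(C)(C)C(C)(C)O2)=C(O1)[C@@H]3COC(C)(C)O3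
F8 | step 8 | (4R,5S)-4-[(4S)-2,2-dimethyl-1,3-dioxolan-4-yl]-4-hydroxy-5-[(1E,5Z)-6-iodo-2-methylhepta-1,5-dien-1-yl]-3-methylideneoxolan-2-one | C=C1C(=O)O[C@@H](/C=C(\C)CC/C=C(/C)I)[C@@]1(O)[C@@H]2COC(C)(C)O2
F0 | step 13 | none | none
F0 | step 7 | none | none
A1 | alternative 1 | ten-membered (1Z,4E)-diene with C6 triethylsilyl ether, C9 tert-butyldimethylsilyl ether, C7/C8 acetonide and a (trimethylsilyl)ethynyl group on C7 | CC[Si](CC)(CC)O[C@H]2/C=C(\C)CC/C=C(/C)[C@@H](O[Si](C)(C)C(C)(C)C)[C@H](OC(C)(C)O3)[C@@]23C#C[Si](C)(C)C
A2 | alternative 1 | open-chain precursor of A1 with a C2=C3–C4=C5 diene and a (Z)-alkenyl iodide at C1 | C=C/C(C)=C/[C@H](O[Si](CC)(CC)CC)[C@@]1(C#C[Si](C)(C)C)OC(C)(C)O[C@H]1[C@H](O[Si](C)(C)C(C)(C)C)/C(C)=C\I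
A3 | alternative 2 | 26 with O8 as 4-methoxybenzyl ether and O9 as tert-butyldimethylsilyl ether | C=C1C(=O)O[C@H]2/C=C(\C)CC/C=C(/C)[C@@H](O[Si](C)(C)C(C)(C)C)[C@H](OCc3ccc(OC)cc3)[C@@]12O
A4 | alternative 2 | ten-membered C7 ketone carrying the O6 acrylate, O8 4-methoxybenzyl ether and O9 tert-butyldimethylsilyl ether | C=CC(=O)O[C@H]1/C=C(\C)CC/C=C(/C)[C@@H](O[Si](C)(C)C(C)(C)C)[C@H](OCc2ccc(OC)cc2)C1=O
A5 | alternative 3 | ten-membered (1E,4E)-diene C10 enol triflate with C6 silyl ether, C9 4-methoxybenzyl ether, C7/C8 acetonide and a 3-(silyloxy)prop-1-en-2-yl group on C7 | CC(C)(C)[Si](C)(C)O[C@H]2/C=C(\C)CC/C=C(/OS(=O)(=O)C(F)(F)F)[C@@H](OCc1ccc(OC)cc1)[C@H](OC(C)(C)O3)[C@@]23C(=C)CO[Si](C)(C)C(C)(C)C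
A6 | alternative 3 | cis-1-vinyl-2-isopropenylcyclohexanol precursor of A5 (one of the two cis arrangements) | C=C[C@@]1(O)[C@@H](C(C)=C)[C@H](O[Si](C)(C)C(C)(C)C)[C@@]2(C(=C)CO[Si](C)(C)C(C)(C)C)OC(C)(C)O[C@H]2[C@@H]1OCc1ccc(OC)cc1
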